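**Retrosynthetic overview**
- The target flavone comes from its 3'-O-benzyl-5-O-methyl ether by hydrogenolysis, then chelation-controlled cleavage of the peri 5-OMe.
- The γ-pyranone ring is the only ring built, and it is formed last, by oxidative cyclisation of a 2'-hydroxychalcone.
- Key C–C bond (flavone C2–C3 precursor): intermolecular Claisen–Schmidt aldol condensation of 2-hydroxy-4,5,6-trimethoxyacetophenone with 3-(benzyloxy)-2,4,5-trimethoxybenzaldehyde.
- The acetophenone comes from ortho-acetylation of 3,4,5-trimethoxyphenol.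
- The aldehyde comes from 2,6-dimethoxyphenol by O-benzylation and two bromination / Br–Li formylation rounds; the first CHO steers the second bromination and is then turned into OMe by Baeyer–Villiger oxidation.

Assumption: the target has no stereocentre, so it is made as the single achiral compound shown; the only stereo-element on the way is the E-alkene of chalcone 18.

**Step 1**
Reactants: 1 2,6-dimethoxyphenol
Product: 2 2-(benzyloxy)-1,3-dimethoxybenzene
Conditions: BnBr, K2CO3, DMF, 60 °C
Reagents that add atoms: benzyl bromide BrCc1ccccc1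
Why: Williamson ether synthesis (SN2) masks the phenol, so that later bromination is steered by the two methoxy groups and not to the position para to a free OH.

**Step 2**
Reactants: 2 2-(benzyloxy)-1,3-dimethoxybenzene
Product: 3 3-(benzyloxy)-1-bromo-2,4-dimethoxybenzene
Conditions: NBS (1.0 equiv), MeCN, 0 °C to rt
Reagents that add atoms: N-bromosuccinimide O=C1CCC(=O)N1Br
Why: Electrophilic aromatic bromination goes ortho to one terminal OMe and para to the other, as with 1,2,3-trimethoxybenzene, because the twisted central OBn is a poor para donor.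

**Step 3**
Reactants: 3 3-(benzyloxy)-1-bromo-2,4-dimethoxybenzene
Product: 6 3-(benzyloxy)-2,4-dimethoxybenzaldehyde, via aryllithium 4 (not isolated), via lithium hemiaminalate 5 (not isolated)
Conditions: n-BuLi, THF, −78 °C; DMF, −78 to 0 °C; then 1 M HCl
Reagents that add atoms: N,N-dimethylformamide CN(C)C=O
Why: Bromine–lithium exchange followed by formylation with DMF (Bouveault-type) puts the CHO exactly at the former C–Br carbon, and the tetrahedral adduct 5 blocks over-addition until the acid quench.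

**Step 4**
Reactants: 6 3-(benzyloxy)-2,4-dimethoxybenzaldehyde
Product: 7 3-(benzyloxy)-5-bromo-2,4-dimethoxybenzaldehyde
Conditions: NBS (1.1 equiv), DMF, rt
Reagents that add atoms: N-bromosuccinimide O=C1CCC(=O)N1Br
Why: Electrophilic aromatic bromination is directed to C5, which is ortho to 4-OMe, para to 2-OMe and meta to CHO, whereas C6 is ortho to the deactivating CHO (same outcome as for 2,4-dimethoxybenzaldehyde).

**Step 5**
Reactants: 7 3-(benzyloxy)-5-bromo-2,4-dimethoxybenzaldehyde
Product: 9 3-(benzyloxy)-5-bromo-2,4-dimethoxyphenol, via aryl formate 8 (not isolated)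
Conditions: mCPBA, CH2Cl2, rt; then K2CO3 (cat.), MeOH, rt
Reagents that add atoms: meta-chloroperoxybenzoic acid OOC(=O)c1cccc(Cl)c1
Why: Baeyer–Villiger (Dakin-type) oxidation with migration of the electron-rich aryl group gives formate 8, and mild methanolysis frees the phenol, turning the directing CHO into the future 5'-oxygen.

**Step 6**
Reactants: 9 3-(benzyloxy)-5-bromo-2,4-dimethoxyphenol
Product: 10 3-(benzyloxy)-1-bromo-2,4,5-trimethoxybenzene
Conditions: MeI, K2CO3, acetone, reflux
Reagents that add atoms: iodomethane CI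
Why: Williamson O-methylation (SN2) of the only free phenol; no other nucleophilic site is present.

**Step 7**
Reactants: 10 3-(benzyloxy)-1-bromo-2,4,5-trimethoxybenzene
Product: 13 3-(benzyloxy)-2,4,5-trimethoxybenzaldehyde, via aryllithium 11 (not isolated), via lithium hemiaminalate 12 (not isolated)
Conditions: n-BuLi, THF, −78 °C; DMF, −78 to 0 °C; then 1 M HCl
Reagents that add atoms: N,N-dimethylformamide CN(C)C=O
Why: Bromine–lithium exchange at −78 °C outpaces benzylic deprotonation, and DMF formylation gives the tetra-oxygenated benzaldehyde with the regiochemistry fixed by the bromine.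

**Step 8**
Reactants: 14 3,4,5-trimethoxyphenol
Product: 16 1-(2-hydroxy-4,5,6-trimethoxyphenyl)ethanone, via difluoroboron chelate 15 (not isolated)
Conditions: AcOH, BF3·OEt2 (3 equiv), 90 °C; then H2O/EtOH, 60 °C
Reagents that add atoms: acetic acid CC(=O)O
Why: BF3-mediated Friedel–Crafts (Fries-type) ortho-acylation works because both free positions are equivalent and ortho to OH, and trapping as chelate 15 stops a second acylation.

**Step 9**
Reactants: 16 1-(2-hydroxy-4,5,6-trimethoxyphenyl)ethanone; 13 3-(benzyloxy)-2,4,5-trimethoxybenzaldehyde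
Product: 18 (E)-3-[3-(benzyloxy)-2,4,5-trimethoxyphenyl]-1-(2-hydroxy-4,5,6-trimethoxyphenyl)prop-2-en-1-one, via aldol adduct 17 (not isolated)
Conditions: KOH (50% aq., excess), EtOH, rt, 24–48 h; then 1 M HCl
Reagents that add atoms: none
Why: In this Claisen–Schmidt crossed aldol condensation the methyl ketone enolate adds to the non-enolisable aldehyde, and E1cB dehydration of racemic aldol 17 gives the thermodynamically favoured E-enone, so no stereocentre remains.

**Step 10**
Reactants: 18 (E)-3-[3-(benzyloxy)-2,4,5-trimethoxyphenyl]-1-(2-hydroxy-4,5,6-trimethoxyphenyl)prop-2-en-1-one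
Product: 20 2-[3-(benzyloxy)-2,4,5-trimethoxyphenyl]-5,6,7-trimethoxy-4H-chromen-4-one, via flavanone 19 (not isolated)
Conditions: I2 (10 mol %), DMSO, 120 °C; then aq. Na2S2O3 wash
Reagents that add atoms: none
Why: I2/DMSO oxidative cyclisation proceeds by intramolecular oxa-Michael addition to racemic flavanone 19, then α-iodination and HI elimination, with DMSO re-oxidising HI to I2.

**Step 11**
Reactants: 20 2-[3-(benzyloxy)-2,4,5-trimethoxyphenyl]-5,6,7-trimethoxy-4H-chromen-4-one
Product: 21 2-(3-hydroxy-2,4,5-trimethoxyphenyl)-5,6,7-trimethoxy-4H-chromen-4-one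
Conditions: H2 (1 atm), 10% Pd/C, EtOAc/MeOH, rt
Reagents that add atoms: none
Why: Catalytic hydrogenolysis cleaves the benzyl aryl ether, while the vinylogous-ester C2=C3 bond of the flavone is not reduced at 1 atm and rt.

**Step 12**
Reactants: 21 2-(3-hydroxy-2,4,5-trimethoxyphenyl)-5,6,7-trimethoxy-4H-chromen-4-one
Product: 23 psiadiarabicin, 5-hydroxy-2-(3-hydroxy-2,4,5-trimethoxyphenyl)-6,7-dimethoxy-4H-chromen-4-one, via bis(dichloroboryl) ether 22 (not isolated)
Conditions: BCl3 (1 M in CH2Cl2, 2.5 equiv), CH2Cl2, −78 to 0 °C; then 1 M HCl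
Reagents that add atoms: none
Why: In this chelation-controlled Lewis-acid ether cleavage, BCl3 held between the 4-carbonyl and the peri 5-OMe delivers chloride to that methyl group only, and hydrolysis of 22 frees both phenols.

**Compound list**
1 | 2,6-dimethoxyphenol | COc1cccc(OC)c1O | starting material
2 | 2-(benzyloxy)-1,3-dimethoxybenzene | COc1cccc(OC)c1OCc1ccccc1 | intermediate
3 | 3-(benzyloxy)-1-bromo-2,4-dimethoxybenzene | COc1ccc(Br)c(OC)c1OCc1ccccc1 | intermediate
4 | [3-(benzyloxy)-2,4-dimethoxyphenyl]lithium | COc1ccc([Li])c(OC)c1OCc1ccccc1 | intermediate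
5 | lithium [3-(benzyloxy)-2,4-dimethoxyphenyl](dimethylamino)methanolate (racemic) | COc1ccc(C([O-])N(C)C)c(OC)c1OCc1ccccc1.[Li+] | intermediate
6 | 3-(benzyloxy)-2,4-dimethoxybenzaldehyde | COc1ccc(C=O)c(OC)c1OCc1ccccc1 | intermediate
7 | 3-(benzyloxy)-5-bromo-2,4-dimethoxybenzaldehyde | COc1c(Br)cc(C=O)c(OC)c1OCc1ccccc1 | intermediate
8 | 3-(benzyloxy)-5-bromo-2,4-dimethoxyphenyl formate | COc1c(Br)cc(OC=O)c(OC)c1OCc1ccccc1 | intermediate
9 | 3-(benzyloxy)-5-bromo-2,4-dimethoxyphenol | COc1c(Br)cc(O)c(OC)c1OCc1ccccc1 | intermediate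
10 | 3-(benzyloxy)-1-bromo-2,4,5-trimethoxybenzene | COc1cc(Br)c(OC)c(OCc2ccccc2)c1OC | intermediate
11 | [3-(benzyloxy)-2,4,5-trimethoxyphenyl]lithium | COc1cc([Li])c(OC)c(OCc2ccccc2)c1OC | intermediate
12 | lithium [3-(benzyloxy)-2,4,5-trimethoxyphenyl](dimethylamino)methanolate (racemic) | COc1cc(C([O-])N(C)C)c(OC)c(OCc2ccccc2)c1OC.[Li+] | intermediate
13 | 3-(benzyloxy)-2,4,5-trimethoxybenzaldehyde | COc1cc(C=O)c(OC)c(OCc2ccccc2)c1OC | intermediate
14 | 3,4,5-trimethoxyphenol | COc1cc(O)cc(OC)c1OC | starting material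
15 | difluoroboron chelate of 1-(2-hydroxy-4,5,6-trimethoxyphenyl)ethanone | COc1cc2c(c(OC)c1OC)C(C)=[O+][B-](F)(F)O2 | intermediate
16 | 1-(2-hydroxy-4,5,6-trimethoxyphenyl)ethanone | COc1cc(O)c(C(C)=O)c(OC)c1OC | intermediate
17 | 3-[3-(benzyloxy)-2,4,5-trimethoxyphenyl]-3-hydroxy-1-(2-hydroxy-4,5,6-trimethoxyphenyl)propan-1-one (racemic) | COc1cc(O)c(C(=O)CC(O)c2cc(OC)c(OC)c(OCc3ccccc3)c2OC)c(OC)c1OC | intermediate
18 | (E)-3-[3-(benzyloxy)-2,4,5-trimethoxyphenyl]-1-(2-hydroxy-4,5,6-trimethoxyphenyl)prop-2-en-1-one | COc1cc(O)c(C(=O)/C=C/c2cc(OC)c(OC)c(OCc3ccccc3)c2OC)c(OC)c1OC | intermediate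
19 | 2-[3-(benzyloxy)-2,4,5-trimethoxyphenyl]-5,6,7-trimethoxychroman-4-one (racemic) | COc1cc2OC(c3cc(OC)c(OC)c(OCc4ccccc4)c3OC)CC(=O)c2c(OC)c1OC | intermediate
20 | 2-[3-(benzyloxy)-2,4,5-trimethoxyphenyl]-5,6,7-trimethoxy-4H-chromen-4-one | COc1cc2oc(-c3cc(OC)c(OC)c(OCc4ccccc4)c3OC)cc(=O)c2c(OC)c1OC | intermediate
21 | 2-(3-hydroxy-2,4,5-trimethoxyphenyl)-5,6,7-trimethoxy-4H-chromen-4-one | COc1cc2oc(-c3cc(OC)c(OC)c(O)c3OC)cc(=O)c2c(OC)c1OC | intermediate
22 | 5-(dichloroboryloxy)-2-[3-(dichloroboryloxy)-2,4,5-trimethoxyphenyl]-6,7-dimethoxy-4H-chromen-4-one | COc1cc2oc(-c3cc(OC)c(OC)c(OB(Cl)Cl)c3OC)cc(=O)c2c(OB(Cl)Cl)c1OC | intermediate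
23 | psiadiarabicin, 5-hydroxy-2-(3-hydroxy-2,4,5-trimethoxyphenyl)-6,7-dimethoxy-4H-chromen-4-one (achiral) | COc1cc(-c2cc(=O)c3c(O)c(OC)c(OC)cc3o2)c(OC)c(O)c1OC | target

**Totals**
Total step count: 12. Longest linear sequence: 11 steps (steps 1–7, then 9–12, from 2,6-dimethoxyphenol); the acetophenone branch is step 8.

**Three steps most likely to fail, with fallbacks**

Step 4 (bromination of aldehyde 6). The C5 selectivity rests on analogy; attack at C6 or ipso loss of CHO would give the wrong oxygen pattern. The fallback sets out from aryl bromide 3 and comes back at bromophenol 9, avoiding any substitution on an aldehyde. A second bromination of 3 (NBS, MeCN, 40 °C) goes ortho to the remaining unhindered OMe and gives the symmetric 3-(benzyloxy)-1,5-dibromo-2,4-dimethoxybenzene F1. Because both bromines are equivalent, one equivalent of n-BuLi (THF, −78 °C) gives a single [3-(benzyloxy)-5-bromo-2,4-dimethoxyphenyl]lithium F2. Trapping with B(OMe)3 gives dimethyl [3-(benzyloxy)-5-bromo-2,4-dimethoxyphenyl]boronate F3, and oxidation in the same flask with H2O2/AcOH gives 9, after which steps 6 and 7 follow unchanged.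

Step 10 (I2/DMSO oxidative cyclisation). At 120 °C the HI formed may cleave the benzyl or peri-methyl ether, the electron-rich B ring may be iodinated, or the reaction may stall at flavanone 19. The fallback sets out from aryllithium 11 (made from bromide 10 as in step 7) together with acetophenone 16, and comes back at flavone 20. It builds the pyranone through a 1,3-diketone instead of a chalcone. Quenching 11 with methyl chloroformate gives methyl 3-(benzyloxy)-2,4,5-trimethoxybenzoate F4. The dianion of 16 (LiHMDS, 3.5 equiv, THF, −78 °C to reflux) undergoes intermolecular Claisen condensation with F4 to give 1-[3-(benzyloxy)-2,4,5-trimethoxyphenyl]-3-(2-hydroxy-4,5,6-trimethoxyphenyl)propane-1,3-dione F5. Acid-catalysed cyclodehydration (p-TsOH cat., toluene, reflux) then gives 20 with no oxidation step.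

Step 12 (selective 5-O-demethylation). Over-cleavage at 6-OMe is possible, and the 3'-aryloxyborane may assist cleavage of the flanking 2'- or 4'-OMe. The fallback sets out from 21 and comes back at target 23. It runs the Lewis-acid step on a substrate with no free phenol, so the only chelating site is the 4-C=O/5-OMe pair. Acetylation of 21 (Ac2O, pyridine, rt) gives 2-(3-acetoxy-2,4,5-trimethoxyphenyl)-5,6,7-trimethoxy-4H-chromen-4-one F6. BCl3 (1.2 equiv, CH2Cl2, −20 to 0 °C) gives 2-(3-acetoxy-2,4,5-trimethoxyphenyl)-5-(dichloroboryloxy)-6,7-dimethoxy-4H-chromen-4-one F7, which aqueous work-up hydrolyses to 2-(3-acetoxy-2,4,5-trimethoxyphenyl)-5-hydroxy-6,7-dimethoxy-4H-chromen-4-one F8. Mild methanolysis (K2CO3 cat., MeOH, rt) removes the acetate and gives 23.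

**Further compounds**
F1 | step 4 | 3-(benzyloxy)-1,5-dibromo-2,4-dimethoxybenzene | COc1c(Br)cc(Br)c(OC)c1OCc1ccccc1
F2 | step 4 | [3-(benzyloxy)-5-bromo-2,4-dimethoxyphenyl]lithium | COc1c(Br)cc([Li])c(OC)c1OCc1ccccc1
F3 | step 4 | dimethyl [3-(benzyloxy)-5-bromo-2,4-dimethoxyphenyl]boronate | COB(OC)c1cc(Br)c(OC)c(OCc2ccccc2)c1OC
F4 | step 10 | methyl 3-(benzyloxy)-2,4,5-trimethoxybenzoate | COC(=O)c1cc(OC)c(OC)c(OCc2ccccc2)c1OC
F5 | step 10 | 1-[3-(benzyloxy)-2,4,5-trimethoxyphenyl]-3-(2-hydroxy-4,5,6-trimethoxyphenyl)propane-1,3-dione | COc1cc(O)c(C(=O)CC(=O)c2cc(OC)c(OC)c(OCc3ccccc3)c2OC)c(OC)c1OC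
F6 | step 12 | 2-(3-acetoxy-2,4,5-trimethoxyphenyl)-5,6,7-trimethoxy-4H-chromen-4-one | COc1cc2oc(-c3cc(OC)c(OC)c(OC(C)=O)c3OC)cc(=O)c2c(OC)c1OC
F7 | step 12 | 2-(3-acetoxy-2,4,5-trimethoxyphenyl)-5-(dichloroboryloxy)-6,7-dimethoxy-4H-chromen-4-one | COc1cc2oc(-c3cc(OC)c(OC)c(OC(C)=O)c3OC)cc(=O)c2c(OB(Cl)Cl)c1OC
F8 | step 12 | 2-(3-acetoxy-2,4,5-trimethoxyphenyl)-5-hydroxy-6,7-dimethoxy-4H-chromen-4-one | COc1cc2oc(-c3cc(OC)c(OC)c(OC(C)=O)c3OC)cc(=O)c2c(O)c1OC
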